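We decide to follow one number, the fraction of electrophile left, and to carry with it the share of the nucleophile that is free to react.

- zeta: electrophile 0.10 M; nucleophile 0.100 M; solid base 0.0500 M; time 10 d
- delta: electrophile 0.10 M; nucleophile 0.130 M; solid base 0.0500 M; time 10 d

    nucleophile + acid set free ⇌ protonated nucleophile, settled at all times (K1 = 5900 /M)
    solid base ⇌ free base, rate k2*(cs2 - [free base]) while solid is left; crystals form when [free base] > cs2 (cs2 = 0.070 M, k2 = 0.0010 /min)
    electrophile + nucleophile → acid set free + product (k3 = 0.0047 /M/min)
    acid set free + free base ⇌ salt of the base, settled at all times (K4 = 2.4 × 10⁵ /M)
    nucleophile ⇌ dormant form (K5 = 2.8, k5 = 0.0015 /min)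
    2 nucleophile → homo dimer (k6 = 0.0018 /M/min)

* part of the electrophile that has reacted at the end, zeta
* part of the electrophile that has reacted at the end, delta
* what raising the concentration of nucleophile from its lowest to its highest value here does to the part of the electrophile that has reacted (changes below 5 percentage points count as none) (it falls / no change / it rises)

- a step written with two of one species runs at k times the square of its concentration and takes two of it each time
- given per volume of solution although it is solid: solid base
- at the start none of the solid base is in solution
- run time (zeta): 10 d

With the main step alone, the equal charges of zeta make the reciprocal of [electrophile] grow linearly in time, which leaves 12.9% after 10 d. Now add the dormant form. Nucleophile and dormant form make a pool, and [nucleophile] over [pool] at balance is 0.263, the free share. The main step then runs with the constant 0.00124 /M/min, so its time in zeta is 8090 min. Because balance returns within 491 min, the pool may be treated as one species, and zeta leaves 36.0%.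

Next comes the acid. Because the free base binds it more strongly and dissolves on a time scale of 1000 min, a product costs one nucleophile until 0.0500 M of product stands; after that the acid takes a second nucleophile as protonated nucleophile. Last, the homo dimer takes a further 0.202 nucleophile per product, a selectivity factor reckoned with [pool] set equal to [electrophile], and we keep it for delta.

The price is therefore 1.20, then 2.20. At a steady price s, [pool] − s[electrophile] stays constant, and [pool]/[electrophile] changes exponentially with rate constant keff times that constant. The first leg ends at 9030 min in zeta and 6000 min in delta. At the end, zeta has 41.3% left, so 58.7% has reacted. Delta has 31.4% left, so 68.6% has reacted. The gap of 9.9 percentage points gives our verdict on the trend: it rises.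

The forecast, which lets the base take up the first acid and then holds “After that, each electrophile consumed costs two nucleophiles”, a cost in two stages like ours, gives 57% for zeta and 65% for delta, both lower than ours, and also says it rises.

The simulation gives 56.4% for zeta and 64.7% for delta, so it rises, by 8.3 points. In zeta at 1.75 d, the half-life of nucleophile by the forward step to the dormant form is 0.32 d, shorter than the 1.4 d by the main step. The free share read at the end is 0.230 in zeta and 0.233 in delta, against 0.263 at balance.

(The constants used here are invented; the run is a simulation.)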